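**Retrosynthetic overview**
- Target ⇒ the same lactone carrying COOH instead of CH2OH at C4. The chemoselective COOH → CH2OH reduction comes last.
- Lactone acid ⇒ C7–O disconnection (key step) to C2-symmetric (2S,3S)-2,3-bis(4-hydroxy-3-methoxybenzyl)succinic acid. Dehydrogenative lactonisation through a p-quinone methide closes the ring and sets C7. The 3,4-cis relation is already encoded in the S,S diacid.
- Diacid ⇒ C8–C8' disconnection: auxiliary-controlled oxidative homocoupling of an N-(dihydroferuloyl)oxazolidinone, which sets C8 and C8'.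
- Imide ⇒ dihydroferulic acid + (R)-4-benzyl-2-oxazolidinone, with the phenol masked as its pivalate in the same pot.
- Ring order: there is only one ring to form, the γ-lactone, and it is closed in the fourth step.

Assumption: lignan numbering is used (C7/C7' benzylic carbons, C8/C8' methines, C9/C9' carboxyl-derived carbons; the unprimed half receives the lactone oxygen at C7), and 1 and 2 are taken as inexpensive catalogue chemicals (2 is recovered).

**Step 1**
Reactants: 1 3-(4-hydroxy-3-methoxyphenyl)propanoic acid (dihydroferulic acid); 2 (R)-4-benzyl-2-oxazolidinone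
Product: 4 (4R)-4-benzyl-3-{3-[3-methoxy-4-(pivaloyloxy)phenyl]propanoyl}-1,3-oxazolidin-2-one, via mixed pivalic anhydride 3 (not isolated)
Conditions: PivCl (2.2 equiv), Et3N (3.5 equiv), THF, −20 to 0 °C; then LiCl, 2, rt
Reagents that add atoms: pivaloyl chloride, CC(C)(C)C(=O)Cl
Why: Mixed-anhydride N-acylation (PivCl/LiCl protocol): PivCl pivaloylates both carboxylate and phenol, the auxiliary attacks the unhindered carbonyl of 3, and the aryl pivalate stays as the phenol mask; no new stereocentre.

**Step 2**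
Reactants: 4 (two molecules)
Product: 6 (2S,3S)-1,4-bis[(4R)-4-benzyl-2-oxo-1,3-oxazolidin-3-yl]-2,3-bis[3-methoxy-4-(pivaloyloxy)benzyl]butane-1,4-dione, via lithium Z-enolate 5 (not isolated)
Conditions: LiN(iPr)2 (1.1 equiv), THF, −78 °C; then TiCl4 (1.1 equiv), −78 °C to rt
Reagents that add atoms: none
Why: Oxidative enolate homocoupling under oxazolidinone control: TiCl4 (tetravalent titanium going to trivalent titanium) oxidises the chelated Z-enolate, and each α-carbon bonds on the face away from the auxiliary benzyl group, so the R auxiliary gives S at both C8 and C8'; the minor meso-type isomer is removed by chromatography.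

**Step 3**
Reactants: 6
Product: 8 (2S,3S)-2,3-bis(4-hydroxy-3-methoxybenzyl)succinic acid, via diperoxy acid 7 (not isolated)
Conditions: LiOH (8 equiv), 30% H2O2 (16 equiv), THF–H2O 3:1, 0 °C to rt; then Na2SO3; then HCl to pH 2
Reagents that add atoms: hydrogen peroxide, OO
Why: Evans LiOOH hydrolysis cleaves the exocyclic imide carbonyls without α-epimerisation, the aryl pivalates are perhydrolysed in the same pot, and sulfite reduces the peracids; no stereocentre is touched.

**Step 4**
Reactants: 8
Product: 10 (2R,3R,4S)-4-(4-hydroxy-3-methoxybenzyl)-2-(4-hydroxy-3-methoxyphenyl)-5-oxotetrahydrofuran-3-carboxylic acid, via p-quinone methide 9 (not isolated)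
Conditions: DDQ (0.8 equiv, slow addition), 4 Å MS, 1,4-dioxane, 20 °C
Reagents that add atoms: none
Why: Proposed new method: a phenol-gated dehydrogenative γ-lactonisation in which DDQ removes hydride from the benzylic C7–H of one free 4-alkylguaiacol unit (the two benzylic CH2 groups of C2-symmetric 8 are homotopic, so there is no site issue) to give p-quinone methide 9, whose exocyclic carbon is captured 5-exo-trig by the C9' carboxyl group (the C9 carboxyl could only give a β-lactone) faster than tautomerisation or arene attack; C8 and C8' are untouched, which fixes the 3,4-cis relation, and the aryl group ends anti to the C4 carboxyl (7R) because the alternative is the all-cis lactone and the O-addition is reversible; sub-stoichiometric DDQ limits a second oxidation and unreacted 8 is recycled; the closest known reaction types are DDQ benzylic alkoxylation of 4-alkylphenols through quinone methides, carboxyl capture of quinone methides in the oxidative dimerisation of ferulic acid, and radical benzylic C–H lactonisation of 4-arylbutanoic acids, none of which has been shown on an unprotected bis(phenol) succinic acid.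

**Step 5**
Reactants: 10
Product: 11 (3S,4S,5R)-3-(4-hydroxy-3-methoxybenzyl)-5-(4-hydroxy-3-methoxyphenyl)-4-(hydroxymethyl)dihydrofuran-2(3H)-one (target)
Conditions: BH3·THF (3.5 equiv), THF, 0 °C to rt; then H2O (pH 5 work-up)
Reagents that add atoms: none
Why: Chemoselective borane reduction: the free acid reacts through an acyloxyborane far faster than the lactone, the phenols only consume hydride, and the base-free medium protects the epimerisable cis C3 centre and prevents translactonisation; no new stereocentre.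

**Compound list**
1 | 3-(4-hydroxy-3-methoxyphenyl)propanoic acid | COc1cc(CCC(=O)O)ccc1O | starting material
2 | (R)-4-benzyl-2-oxazolidinone | O=C1N[C@H](Cc2ccccc2)CO1 | starting material
3 | 3-[3-methoxy-4-(pivaloyloxy)phenyl]propanoic pivalic anhydride | CC(C)(C)C(=O)OC(=O)CCc1ccc(OC(=O)C(C)(C)C)c(OC)c1 | intermediate
4 | (4R)-4-benzyl-3-{3-[3-methoxy-4-(pivaloyloxy)phenyl]propanoyl}-1,3-oxazolidin-2-one | COc1cc(CCC(=O)N2[C@H](Cc3ccccc3)COC2=O)ccc1OC(=O)C(C)(C)C | intermediate
5 | lithium Z-enolate of 4 | [Li+].[O-]/C(=C\Cc1ccc(OC(=O)C(C)(C)C)c(OC)c1)N1[C@H](Cc2ccccc2)COC1=O | intermediate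
6 | (2S,3S) bis-imide dimer | O=C(N1[C@H](Cc2ccccc2)COC1=O)[C@@H](Cc1ccc(OC(=O)C(C)(C)C)c(OC)c1)[C@H](Cc1ccc(OC(=O)C(C)(C)C)c(OC)c1)C(=O)N1[C@H](Cc2ccccc2)COC1=O | intermediate
7 | (2S,3S)-2,3-bis(4-hydroxy-3-methoxybenzyl)butanediperoxoic acid | OOC(=O)[C@@H](Cc1ccc(O)c(OC)c1)[C@H](Cc1ccc(O)c(OC)c1)C(=O)OO | intermediate
8 | (2S,3S)-2,3-bis(4-hydroxy-3-methoxybenzyl)succinic acid | OC(=O)[C@@H](Cc1ccc(O)c(OC)c1)[C@H](Cc1ccc(O)c(OC)c1)C(=O)O | intermediate
9 | mono-p-quinone methide of 8 | OC(=O)[C@@H](Cc1ccc(O)c(OC)c1)[C@H](C=C1C=CC(=O)C(OC)=C1)C(=O)O | intermediate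
10 | (2R,3R,4S)-4-(4-hydroxy-3-methoxybenzyl)-2-(4-hydroxy-3-methoxyphenyl)-5-oxotetrahydrofuran-3-carboxylic acid | COc1cc(C[C@@H]2C(=O)O[C@@H](c3ccc(O)c(OC)c3)[C@@H]2C(=O)O)ccc1O | intermediate
11 | (3S,4S,5R)-3-(4-hydroxy-3-methoxybenzyl)-5-(4-hydroxy-3-methoxyphenyl)-4-(hydroxymethyl)dihydrofuran-2(3H)-one | COc1cc(C[C@@H]2C(=O)O[C@@H](c3ccc(O)c(OC)c3)[C@@H]2CO)ccc1O | target

**Total step count:** 5. **Longest linear sequence:** 5.

**Three steps most likely to fail**

**Step 4 (proposed new step)**
- *Statistical limit.* The two guaiacyl units react independently. At 0.8 equiv DDQ the expected distribution is about 48% of 10, 36% recovered 8 and 16% over-oxidised dilactone.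
- *Side reactions.* The quinone methide may tautomerise to the benzylidene succinic acid. It may also be attacked by the second arene to give an aryltetralin.
- *Fallback (known chemistry).* It sets out from 8 and comes back at 10.
  - Schotten–Baumann acetylation (Ac2O, aq NaOH, 0 °C) gives (2S,3S)-2,3-bis(4-acetoxy-3-methoxybenzyl)succinic acid F1.
  - The established radical benzylic C–H lactonisation of 4-arylbutanoic acids (PhI(OAc)2, KBr, CH2Cl2, rt, about 1 equiv) converts it into the bis-O-acetyl lactone acid F2. Here too the carboxyl closes anti to the C4 substituent.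
  - Brief treatment with pyrrolidine (CH2Cl2, 0 °C) removes only the aryl acetates and gives 10.

**Step 2**
- *Risks.* The aryl pivalate must survive LiN(iPr)2 and TiCl4, the yield of such dimerisations is moderate, and the S,S to meso-type ratio may be lower than hoped.
- *Fallback.* It sets out from 1 and comes back at 8, replacing auxiliary control by classical resolution.
  - BnBr and K2CO3 in DMF give benzyl 3-[4-(benzyloxy)-3-methoxyphenyl]propanoate F3.
  - LiN(iPr)2 followed by 0.5 equiv I2 couples the ester enolate through the α-iodo ester. Racemic dibenzyl (2S*,3S*)-2,3-bis[4-(benzyloxy)-3-methoxybenzyl]succinate F4 is then separated from its meso isomer.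
  - H2 over Pd/C gives racemic (2S*,3S*)-2,3-bis(4-hydroxy-3-methoxybenzyl)succinic acid F5.
  - Crystallisation with 1-phenylethylamine gives the bis(1-phenylethylammonium) (2S,3S)-succinate salt F6. The amine enantiomer is chosen by screening to deliver this salt.
  - Acidification releases 8.

**Step 5**
- *Risks.* Partial reduction of the lactone, sluggish reaction of poorly soluble aryl borates, or migration of the lactone to the new primary alcohol during work-up.
- *Fallback.* It sets out from 10 and comes back at 11.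
  - ClCO2Et (3.3 equiv) and N-methylmorpholine in THF at −15 °C give the tris(ethoxycarbonyl) derivative F7. This is a mixed carboxylic carbonic anhydride in which both phenols are ethyl carbonates, so no phenoxide can expel the benzylic carboxylate.
  - NaBH4 in water at −15 °C reduces only the mixed anhydride and gives the bis(ethyl carbonate) of the target F8.
  - Pyrrolidine (CH2Cl2, 0 °C) removes the aryl carbonates and gives 11.

**Further compounds**
F1 | step 4 | (2S,3S)-2,3-bis(4-acetoxy-3-methoxybenzyl)succinic acid | OC(=O)[C@@H](Cc1ccc(OC(C)=O)c(OC)c1)[C@H](Cc1ccc(OC(C)=O)c(OC)c1)C(=O)O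
F2 | step 4 | (2R,3R,4S)-4-(4-acetoxy-3-methoxybenzyl)-2-(4-acetoxy-3-methoxyphenyl)-5-oxotetrahydrofuran-3-carboxylic acid | COc1cc(C[C@@H]2C(=O)O[C@@H](c3ccc(OC(C)=O)c(OC)c3)[C@@H]2C(=O)O)ccc1OC(C)=O
F3 | step 2 | benzyl 3-[4-(benzyloxy)-3-methoxyphenyl]propanoate | COc1cc(CCC(=O)OCc2ccccc2)ccc1OCc1ccccc1
F4 | step 2 | racemic dibenzyl (2S*,3S*)-2,3-bis[4-(benzyloxy)-3-methoxybenzyl]succinate (both enantiomers) | O=C(OCc1ccccc1)[C@@H](Cc1ccc(OCc2ccccc2)c(OC)c1)[C@H](Cc1ccc(OCc2ccccc2)c(OC)c1)C(=O)OCc1ccccc1.O=C(OCc1ccccc1)[C@H](Cc1ccc(OCc2ccccc2)c(OC)c1)[C@@H](Cc1ccc(OCc2ccccc2)c(OC)c1)C(=O)OCc1ccccc1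
F5 | step 2 | racemic (2S*,3S*)-2,3-bis(4-hydroxy-3-methoxybenzyl)succinic acid (both enantiomers) | OC(=O)[C@@H](Cc1ccc(O)c(OC)c1)[C@H](Cc1ccc(O)c(OC)c1)C(=O)O.OC(=O)[C@H](Cc1ccc(O)c(OC)c1)[C@@H](Cc1ccc(O)c(OC)c1)C(=O)O
F6 | step 2 | bis(1-phenylethylammonium) (2S,3S)-2,3-bis(4-hydroxy-3-methoxybenzyl)succinate (the amine, a single enantiomer, is drawn without its configuration) | [O-]C(=O)[C@@H](Cc1ccc(O)c(OC)c1)[C@H](Cc1ccc(O)c(OC)c1)C(=O)[O-].CC([NH3+])c1ccccc1.CC([NH3+])c1ccccc1
F7 | step 5 | ethoxycarbonyl mixed anhydride of 10 with both phenols as ethyl carbonates | COc1cc(C[C@@H]2C(=O)O[C@@H](c3ccc(OC(=O)OCC)c(OC)c3)[C@@H]2C(=O)OC(=O)OCC)ccc1OC(=O)OCC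
F8 | step 5 | bis(ethyl carbonate) of 11 | COc1cc(C[C@@H]2C(=O)O[C@@H](c3ccc(OC(=O)OCC)c(OC)c3)[C@@H]2CO)ccc1OC(=O)OCC
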